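**Plan**
- Retrosynthetic cuts, in order: the enol δ-lactone that masks the propanoic acid and the C7 ketone; the C6–prenyl bond (dearomatising allylation); C8–CH(Ph) and O7–C(=O) (annulation with cinnamaldehyde); the aryl C6–CH2 bond to the cyclobutylmethyl unit; last, O1–C2 and C4–C3 of the dihydropyranone.
- Forward: the dihydropyranone ring is built first by annulating but-2-yne onto a phloroglucinaldehyde; then the C6 side chain is attached, the δ-lactone ring is closed, C6 is made quaternary, and the lactone is opened.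
- Enabling feature: in the ring O1–C2–C3–C4(=O)–C4a–C8a, O1 and the C4 carbonyl are ortho on the carbocycle, so the ring is a salicylaldehyde (O–H plus formyl C–H) that has taken up but-2-yne as C2–C3. In the phloroglucinol carbocycle both ortho O–H groups are equivalent, so ring closure has no regiochemical choice.
- Stereochemistry: cyclobutane (1R,3S) from (−)-verbenone; C2 by quinine and C3 by equilibration to trans; the benzylic centre by a chiral carbene catalyst; the quaternary C6 by a chiral Pd–allyl catalyst.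

Key step: step 2

Assumption: the sense of induction of two of the chiral catalysts (quinine, the triazolylidene carbene) is taken from their closest analogues; if one proves opposite on these substrates, its mirror-image or pseudo-enantiomeric form is used in the same step. Step 11 is written for the diphosphine enantiomer that gives 20.

**Step 1**
Reactants: 1 2,4,6-trihydroxybenzaldehyde
Product: 2 4-[(tert-butyldimethylsilyl)oxy]-2,6-dihydroxybenzaldehyde
Conditions: TBSCl (1.05 equiv), imidazole (2.2 equiv), DMF, 0 °C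
Reagents that add atoms: tert-butyldimethylsilyl chloride, CC(C)(C)[Si](C)(C)Cl
Why: Selective silyl ether formation, since the para hydroxyl is the most acidic and the only one not hydrogen-bonded to the formyl group, so one equivalent should cap it and leave both ortho hydroxyls free.

**Step 2**
Reactants: 2 4-[(tert-butyldimethylsilyl)oxy]-2,6-dihydroxybenzaldehyde; 3 but-2-yne
Product: 6 (2R,3R)-7-[(tert-butyldimethylsilyl)oxy]-5-hydroxy-2,3-dimethylchroman-4-one, via tigloyl ketone 4 (not isolated), via cis-chromanone 5 (not isolated)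
Conditions: [Rh(cod)OMe]2 (2.5 mol%), dppf (5 mol%), but-2-yne (3 equiv), PhCl, 70 °C, sealed tube; then (−)-quinine (20 mol%), 10 °C; then MgI2 (20 mol%), i-Pr2NEt (40 mol%), rt
Reagents that add atoms: none
Why: A Rh(I) phenoxide formed from one ortho hydroxyl inserts into the chelated formyl C–H, adds syn across but-2-yne and reductively eliminates the (E)-2-methylbut-2-enoyl ketone 4 (C4–C3 bond); quinine then pairs with the second ortho hydroxyl and delivers it to the enone β-carbon (O1–C2 bond), and the Mg/amine couple equilibrates the α-centre by soft enolisation. The closest known reaction types are the tandem Rh-catalysed alkyne hydroacylation/oxa-Michael addition of salicylaldehydes to trans-2,3-disubstituted chroman-4-ones and the cinchona-alkaloid-catalysed oxa-Michael cyclisation of o-tigloylphenols. The dihydropyranone ring closes by 6-endo-trig attack of oxygen on the enone. C2 (R) is set by the alkaloid, which should shield one enone face in the ion pair, and C3 (R) by thermodynamic control, the trans isomer carrying both methyl groups pseudo-equatorial. The step needs chemoselectivity for hydroacylation over decarbonylation, which the O–Rh–acyl chelate secures; no regiochemical choice arises because the two ortho hydroxyls of 2 are equivalent and the alkyne is symmetrical, and no base is present until the alkaloid is added cold, which should keep racemic closure low.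

**Step 3**
Reactants: 6 (2R,3R)-7-[(tert-butyldimethylsilyl)oxy]-5-hydroxy-2,3-dimethylchroman-4-one
Product: 7 (2R,3R)-7-[(tert-butyldimethylsilyl)oxy]-5-hydroxy-6-iodo-2,3-dimethylchroman-4-one
Conditions: BnMe3N·ICl2 (1.05 equiv), CaCO3 (1.5 equiv), CH2Cl2/MeOH, rt
Reagents that add atoms: benzyltrimethylammonium dichloroiodate, C[N+](C)(C)Cc1ccccc1.Cl[I-]Cl
Why: Electrophilic aromatic iodination; with O7 capped the ring is driven by the free, carbonyl-chelated C5 phenol, and this reagent is known to iodinate 5-hydroxy-7-alkoxy benzopyranones at the ortho carbon C6 and not at C8.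

**Step 4**
Reactants: 8 (1S,5S)-(−)-verbenone
Product: 9 (1S,3R)-3-acetyl-2,2-dimethylcyclobutane-1-carboxylic acid (cis-pinononic acid)
Conditions: RuCl3·xH2O (2 mol%), NaIO4 (4.2 equiv), EtOAc/MeCN/H2O, rt
Reagents that add atoms: sodium periodate, [Na+].[O-]I(=O)(=O)=O; water, O
Why: Ruthenium tetroxide cleavage of the enone C=C with oxidative loss of the α-keto acid carbon should give the cis keto acid with both ring stereocentres of verbenone untouched.

**Step 5**
Reactants: 9 (1S,3R)-3-acetyl-2,2-dimethylcyclobutane-1-carboxylic acid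
Product: 10 (1S,3S)-2,2-dimethyl-3-(prop-1-en-2-yl)cyclobutane-1-carboxylic acid
Conditions: Ph3PCH3Br (2.6 equiv), KOtBu (2.5 equiv), THF, 0 °C to rt; aq. HCl work-up
Reagents that add atoms: methyltriphenylphosphonium bromide, C[P+](c1ccccc1)(c1ccccc1)c1ccccc1.[Br-]
Why: Wittig methylenation of the methyl ketone on the carboxylate salt; the cis-1,3 arrangement is the more stable one, so the basic ylide should not erode the centre next to the ketone.

**Step 6**
Reactants: 10 (1S,3S)-2,2-dimethyl-3-(prop-1-en-2-yl)cyclobutane-1-carboxylic acid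
Product: 11 [(1S,3S)-2,2-dimethyl-3-(prop-1-en-2-yl)cyclobutyl]methanol
Conditions: LiAlH4 (1.5 equiv), THF, 0 °C to rt; aq. NaOH work-up
Reagents that add atoms: none
Why: Hydride reduction of the carboxylic acid to the primary alcohol touches no stereocentre.

**Step 7**
Reactants: 11 [(1S,3S)-2,2-dimethyl-3-(prop-1-en-2-yl)cyclobutyl]methanol
Product: 12 (1S,3S)-1-(iodomethyl)-2,2-dimethyl-3-(prop-1-en-2-yl)cyclobutane
Conditions: I2 (1.2 equiv), PPh3 (1.2 equiv), imidazole (1.5 equiv), CH2Cl2, 0 °C to rt
Reagents that add atoms: iodine, II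
Why: Appel iodination by SN2 displacement at the primary carbon avoids a cyclobutylcarbinyl cation and leaves both stereocentres alone.

**Step 8**
Reactants: 7 (2R,3R)-7-[(tert-butyldimethylsilyl)oxy]-5-hydroxy-6-iodo-2,3-dimethylchroman-4-one; 12 (1S,3S)-1-(iodomethyl)-2,2-dimethyl-3-(prop-1-en-2-yl)cyclobutane
Product: 15 (2R,3R)-7-[(tert-butyldimethylsilyl)oxy]-6-{[(1R,3S)-2,2-dimethyl-3-(prop-1-en-2-yl)cyclobutyl]methyl}-5-hydroxy-2,3-dimethylchroman-4-one, via alkyllithium 13 (not isolated), via alkylzinc chloride 14 (not isolated)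
Conditions: 12, t-BuLi (2.1 equiv), Et2O/pentane, −78 °C; ZnCl2 (1.1 equiv), THF, −78 °C to rt; slow addition to 7, Pd(OAc)2 (3 mol%), SPhos (6 mol%), THF, 25 °C
Reagents that add atoms: none
Why: Negishi sp2–sp3 cross-coupling in which iodine–lithium exchange at −78 °C and transmetalation to zinc avoid radical opening of the cyclobutane, a dialkylbiarylphosphine Pd catalyst couples primary alkylzincs with hindered aryl iodides in the presence of a free phenol, and all stereocentres are β or farther from the metal.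

**Step 9**
Reactants: 15 (2R,3R)-7-[(tert-butyldimethylsilyl)oxy]-6-{[(1R,3S)-2,2-dimethyl-3-(prop-1-en-2-yl)cyclobutyl]methyl}-5-hydroxy-2,3-dimethylchroman-4-one
Product: 16 (2R,3R)-6-{[(1R,3S)-2,2-dimethyl-3-(prop-1-en-2-yl)cyclobutyl]methyl}-5,7-dihydroxy-2,3-dimethylchroman-4-one
Conditions: TBAF (1.1 equiv), AcOH (1.2 equiv), THF, 0 °C
Reagents that add atoms: none
Why: Fluoride cleavage of the aryl silyl ether, buffered with acetic acid so that no free phenoxide or enolate opens or epimerises the dihydropyranone.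

**Step 10**
Reactants: 16 (2R,3R)-6-{[(1R,3S)-2,2-dimethyl-3-(prop-1-en-2-yl)cyclobutyl]methyl}-5,7-dihydroxy-2,3-dimethylchroman-4-one; 17 (E)-cinnamaldehyde
Product: 18 (2R,3R,10S)-6-{[(1R,3S)-2,2-dimethyl-3-(prop-1-en-2-yl)cyclobutyl]methyl}-5-hydroxy-2,3-dimethyl-10-phenyl-2,3,9,10-tetrahydro-4H,8H-pyrano[2,3-f]chromene-4,8-dione (δ-lactone C10a–CH(Ph)–CH2–C(=O)–O7 fused to the chromanone)
Conditions: (5aS,10bR)-N-mesityl aminoindanol-derived triazolium chloride (10 mol%), i-Pr2NEt (30 mol%), 3,3',5,5'-tetra-tert-butyldiphenoquinone (1.2 equiv), 17 (1.5 equiv), THF, rt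
Reagents that add atoms: none
Why: Oxidative N-heterocyclic carbene catalysis, in which the cinnamoyl azolium formed in situ takes conjugate addition from the only free ring carbon (C8 of 16) and the adjacent 7-OH lactonises and releases the carbene, the chiral triazolylidene shielding one face of the acceptor to set the benzylic centre (S).

**Step 11**
Reactants: 18 the tricyclic lactone above; 19 tert-butyl (3-methylbut-2-en-1-yl) carbonate
Product: 20 (2R,3R,6S,10S)-6-{[(1R,3S)-2,2-dimethyl-3-(prop-1-en-2-yl)cyclobutyl]methyl}-2,3-dimethyl-6-(3-methylbut-2-en-1-yl)-10-phenyl-2,3,9,10-tetrahydro-4H,8H-pyrano[2,3-f]chromene-4,5,8(6H)-trione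
Conditions: Pd2(dba)3·CHCl3 (2.5 mol%), trans-DACH-phenyl bis(2-diphenylphosphinobenzamide) ligand (7.5 mol%, the enantiomer that furnishes the 6S configuration of 20), 19 (1.3 equiv), toluene, 0 °C to rt
Reagents that add atoms: none
Why: Pd-catalysed asymmetric allylic dearomatisation (Tsuji–Trost type), in which the C5 phenoxide attacks the unsubstituted terminus of the π-prenyl complex through C6, the least hindered of its ortho/para carbons and the one that leaves a stabilised vinylogous ester, while O-allylation stays reversible and the chiral diphosphine pocket selects the ring face and so the quaternary centre (6S here, 6R in the target by the change in CIP ranking).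

**Step 12**
Reactants: 20 the dearomatised enol lactone above
Product: 21 (3S)-3-[(2R,3R,6R)-6-{[(1R,3S)-2,2-dimethyl-3-(prop-1-en-2-yl)cyclobutyl]methyl}-5-hydroxy-2,3-dimethyl-6-(3-methylbut-2-en-1-yl)-4,7-dioxo-3,4,6,7-tetrahydro-2H-chromen-8-yl]-3-phenylpropanoic acid (CNP0103716.3)
Conditions: LiOH·H2O (2.5 equiv), THF/H2O (3:1), 0 °C; 1 M HCl to pH 3
Reagents that add atoms: lithium hydroxide, [Li+].[OH-]; water, O
Why: Hydroxide should open the enol lactone (an activated acyl enol ester of a vinylogous acid) much faster than any other carbonyl, unmasking the C7 ketone and the propanoic acid, while in the anionic trione C3–H is too weakly acidic for retro-oxa-Michael opening at 0 °C.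

**Compound list**
1 | 2,4,6-trihydroxybenzaldehyde | O=Cc1c(O)cc(O)cc1O | starting material
2 | 4-[(tert-butyldimethylsilyl)oxy]-2,6-dihydroxybenzaldehyde | CC(C)(C)[Si](C)(C)Oc1cc(O)c(C=O)c(O)c1 | intermediate
3 | but-2-yne | CC#CC | starting material
4 | (E)-1-{4-[(tert-butyldimethylsilyl)oxy]-2,6-dihydroxyphenyl}-2-methylbut-2-en-1-one (not isolated) | C/C=C(\C)C(=O)c1c(O)cc(O[Si](C)(C)C(C)(C)C)cc1O | intermediate
5 | (2R,3S)-7-[(tert-butyldimethylsilyl)oxy]-5-hydroxy-2,3-dimethylchroman-4-one, cis (not isolated) | CC(C)(C)[Si](C)(C)Oc1cc(O)c2c(c1)O[C@H](C)[C@H](C)C2=O | intermediate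
6 | (2R,3R)-7-[(tert-butyldimethylsilyl)oxy]-5-hydroxy-2,3-dimethylchroman-4-one, trans | CC(C)(C)[Si](C)(C)Oc1cc(O)c2c(c1)O[C@H](C)[C@@H](C)C2=O | intermediate
7 | (2R,3R)-7-[(tert-butyldimethylsilyl)oxy]-5-hydroxy-6-iodo-2,3-dimethylchroman-4-one | CC(C)(C)[Si](C)(C)Oc1c(I)c(O)c2c(c1)O[C@H](C)[C@@H](C)C2=O | intermediate
8 | (1S,5S)-(−)-verbenone | CC1=CC(=O)[C@H]2C[C@@H]1C2(C)C | starting material
9 | (1S,3R)-3-acetyl-2,2-dimethylcyclobutane-1-carboxylic acid | CC(=O)[C@@H]1C[C@H](C(=O)O)C1(C)C | intermediate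
10 | (1S,3S)-2,2-dimethyl-3-(prop-1-en-2-yl)cyclobutane-1-carboxylic acid | C=C(C)[C@@H]1C[C@H](C(=O)O)C1(C)C | intermediate
11 | [(1S,3S)-2,2-dimethyl-3-(prop-1-en-2-yl)cyclobutyl]methanol | C=C(C)[C@@H]1C[C@H](CO)C1(C)C | intermediate
12 | (1S,3S)-1-(iodomethyl)-2,2-dimethyl-3-(prop-1-en-2-yl)cyclobutane | C=C(C)[C@@H]1C[C@H](CI)C1(C)C | intermediate
13 | {[(1S,3S)-2,2-dimethyl-3-(prop-1-en-2-yl)cyclobutyl]methyl}lithium (not isolated) | C=C(C)[C@@H]1C[C@H](C[Li])C1(C)C | intermediate
14 | {[(1S,3S)-2,2-dimethyl-3-(prop-1-en-2-yl)cyclobutyl]methyl}zinc chloride (not isolated) | C=C(C)[C@@H]1C[C@H](C[Zn]Cl)C1(C)C | intermediate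
15 | (2R,3R)-7-[(tert-butyldimethylsilyl)oxy]-6-{[(1R,3S)-2,2-dimethyl-3-(prop-1-en-2-yl)cyclobutyl]methyl}-5-hydroxy-2,3-dimethylchroman-4-one | C=C(C)[C@@H]1C[C@H](Cc2c(O)c3c(cc2O[Si](C)(C)C(C)(C)C)O[C@H](C)[C@@H](C)C3=O)C1(C)C | intermediate
16 | (2R,3R)-6-{[(1R,3S)-2,2-dimethyl-3-(prop-1-en-2-yl)cyclobutyl]methyl}-5,7-dihydroxy-2,3-dimethylchroman-4-one | C=C(C)[C@@H]1C[C@H](Cc2c(O)c3c(cc2O)O[C@H](C)[C@@H](C)C3=O)C1(C)C | intermediate
17 | (E)-cinnamaldehyde | O=C/C=C/c1ccccc1 | starting material
18 | (2R,3R,10S)-6-{[(1R,3S)-2,2-dimethyl-3-(prop-1-en-2-yl)cyclobutyl]methyl}-5-hydroxy-2,3-dimethyl-10-phenyl-2,3,9,10-tetrahydro-4H,8H-pyrano[2,3-f]chromene-4,8-dione | C=C(C)[C@@H]1C[C@H](Cc2c(O)c3c(c4c2OC(=O)C[C@H]4c2ccccc2)O[C@H](C)[C@@H](C)C3=O)C1(C)C | intermediate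
19 | tert-butyl (3-methylbut-2-en-1-yl) carbonate | CC(C)=CCOC(=O)OC(C)(C)C | starting material
20 | (2R,3R,6S,10S)-6-{[(1R,3S)-2,2-dimethyl-3-(prop-1-en-2-yl)cyclobutyl]methyl}-2,3-dimethyl-6-(3-methylbut-2-en-1-yl)-10-phenyl-2,3,9,10-tetrahydro-4H,8H-pyrano[2,3-f]chromene-4,5,8(6H)-trione | C=C(C)[C@@H]1C[C@H](C[C@@]2(CC=C(C)C)C(OC(=O)C[C@H]3c4ccccc4)=C3C(O[C@H](C)[C@@H](C)C4=O)=C4C2=O)C1(C)C | intermediate
21 | (3S)-3-[(2R,3R,6R)-6-{[(1R,3S)-2,2-dimethyl-3-(prop-1-en-2-yl)cyclobutyl]methyl}-5-hydroxy-2,3-dimethyl-6-(3-methylbut-2-en-1-yl)-4,7-dioxo-3,4,6,7-tetrahydro-2H-chromen-8-yl]-3-phenylpropanoic acid | C=C(C)[C@@H]1C[C@H](C[C@@]2(CC=C(C)C)C(=O)C([C@@H](CC(=O)O)c3ccccc3)=C3O[C@H](C)[C@@H](C)C(=O)C3=C2O)C1(C)C | target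

**Step count**
Total: 12 steps. Longest linear sequence: 9 steps (steps 4 to 12, from 8).

**Steps most likely to fail**

Step 11. The chiral Pd–allyl catalyst may give poor facial selectivity at the new quaternary carbon, since the existing stereocentres are remote, and the weakly nucleophilic chelated mono-phenoxide may stop at O-allylation or take the prenyl unit at its substituted end. The fallback sets out from 18 and changes to a substrate-anion alkylation without catalyst control. Aqueous KOH in MeOH at 0 °C opens the aryl lactone to the tripotassium salt of (3S)-3-[(2R,3R)-6-{[(1R,3S)-2,2-dimethyl-3-(prop-1-en-2-yl)cyclobutyl]methyl}-5,7-dihydroxy-2,3-dimethyl-4-oxochroman-8-yl]-3-phenylpropanoic acid F1. Prenyl bromide then alkylates C6, now flanked by two phenoxide oxygens, with dearomatisation, as in the classical base-mediated gem-prenylation of acylphloroglucinols. Acidification should give 21 together with its C6 epimer F2; the two are diastereomers and would be separated by preparative HPLC. The route is rejoined at 21 and 20 is bypassed.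

Step 10. The acyl azolium may acylate the phenol oxygen instead of forming the C8–C bond, or the catalyst may control the acceptor face poorly with this hindered, moderately nucleophilic arene. The fallback sets out from 16 and uses iminium instead of acyl azolium activation. A diarylprolinol silyl ether (20 mol%) with benzoic acid and cinnamaldehyde 17 in CH2Cl2 should give Friedel–Crafts-type conjugate addition from C8 and hemiacetal closure by the 7-OH to the lactol (2R,3R,10S)-6-{[(1R,3S)-2,2-dimethyl-3-(prop-1-en-2-yl)cyclobutyl]methyl}-5,8-dihydroxy-2,3-dimethyl-10-phenyl-2,3,9,10-tetrahydro-4H,8H-pyrano[2,3-f]chromen-4-one F3. Oxidation with TPAP (cat.) and NMO converts the lactol into 18, where the route is rejoined.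

Step 2. Ring closure may proceed in part without the alkaloid (on Rh phenoxide or thermally), or the ring may open and re-close during the C3 equilibration; both would erode the C2 configuration, and decarbonylation of the electron-rich aldehyde may compete with alkyne insertion. The fallback sets out from 2 and separates C–C bond formation from the asymmetric ring closure. After double deprotonation with MeMgCl, the alkenyllithium made from (E)-2-bromobut-2-ene and t-BuLi (retention of geometry) adds to the chelated aldehyde to give (E)-1-{4-[(tert-butyldimethylsilyl)oxy]-2,6-dihydroxyphenyl}-2-methylbut-2-en-1-ol F4. This is oxidised without purification by MnO2 to enone 4, which is now isolated. Compound 4 is then closed with quinine at low temperature and equilibrated with MgI2/i-Pr2NEt as separate operations, through 5 to 6, where the route is rejoined.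

**Further compounds**
F1 | step 11 | (3S)-3-[(2R,3R)-6-{[(1R,3S)-2,2-dimethyl-3-(prop-1-en-2-yl)cyclobutyl]methyl}-5,7-dihydroxy-2,3-dimethyl-4-oxochroman-8-yl]-3-phenylpropanoic acid | C=C(C)[C@@H]1C[C@H](Cc2c(O)c3c(c([C@@H](CC(=O)O)c4ccccc4)c2O)O[C@H](C)[C@@H](C)C3=O)C1(C)C
F2 | step 11 | (3S)-3-[(2R,3R,6S)-6-{[(1R,3S)-2,2-dimethyl-3-(prop-1-en-2-yl)cyclobutyl]methyl}-5-hydroxy-2,3-dimethyl-6-(3-methylbut-2-en-1-yl)-4,7-dioxo-3,4,6,7-tetrahydro-2H-chromen-8-yl]-3-phenylpropanoic acid (C6 epimer of 21) | C=C(C)[C@@H]1C[C@H](C[C@]2(CC=C(C)C)C(=O)C([C@@H](CC(=O)O)c3ccccc3)=C3O[C@H](C)[C@@H](C)C(=O)C3=C2O)C1(C)C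
F3 | step 10 | (2R,3R,10S)-6-{[(1R,3S)-2,2-dimethyl-3-(prop-1-en-2-yl)cyclobutyl]methyl}-5,8-dihydroxy-2,3-dimethyl-10-phenyl-2,3,9,10-tetrahydro-4H,8H-pyrano[2,3-f]chromen-4-one (lactol, both anomers) | C=C(C)[C@@H]1C[C@H](Cc2c(O)c3c(c4c2OC(O)C[C@H]4c2ccccc2)O[C@H](C)[C@@H](C)C3=O)C1(C)C
F4 | step 2 | (E)-1-{4-[(tert-butyldimethylsilyl)oxy]-2,6-dihydroxyphenyl}-2-methylbut-2-en-1-ol | C/C=C(\C)C(O)c1c(O)cc(O[Si](C)(C)C(C)(C)C)cc1O
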